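Numbering used throughout: each half of the target is numbered C1 (carbamate carbon), C2 (methyl-bearing carbon), C3–C6 (methylenes), C7 (benzylic carbon carrying the side chain) and C8–C11 (side chain, C11 = CHCl2); the second half carries primes.
Assumption: recombinant CylK, expressed in E. coli and purified, is treated as an accessible catalyst and not as a starting material.

## Analysis of the target

Compound 24 is a C2-symmetric [7.7]paracyclophane: a single 22-membered carbocycle built from two resorcinol rings (ring A and ring B), each bound through its 5-position to C1 of one seven-carbon bridge and through its 2-position, the carbon between the two hydroxyls, to C7 of the other bridge. It has six stereocentres, three per half and pairwise identical. C1 (R, benzylic, O-carbamate) and C2 (S, methyl) are neighbours in a syn relationship. C7 (S, benzylic, bearing the 4,4-dichlorobutyl chain C8–C11) is four methylenes away from C2, so neither centre can steer the other. The sensitive groups are two primary carbamates on benzylic carbons, four free phenols on electron-rich rings, and two dichloromethyl termini that would not survive strong base, organometallic reagents or hydrogenolysis. The hard part is the pair of aryl–C7 bonds: a secondary stereogenic carbon must be joined to the most crowded ring position, twice, head to tail, in a way that also closes the 22-membered ring and leaves no protecting-group work on the macrocycle. The strategy rests on the fact that C7 and C7' sit on the ring carbons flanked by two hydroxyls, the most nucleophilic carbon of a 5-alkylresorcinol. This is the bond that the alkylating enzyme CylK forms in cylindrocyclophane biosynthesis from a monomer with a secondary chloride seven carbons from the ring, and because the halves are identical one monomer suffices.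

## Retrosynthetic reasoning

**24 to two molecules of 22 (through 23).** Both aryl–C7 bonds are cut. This halves the problem, removes the macrocycle and puts the two C7 stereocentres into one stereospecific event. Forward, the ring carbon between the hydroxyls of one molecule of 22 must displace chloride from C7 of another with inversion, giving the linear dimer 23, and the same reaction within 23 must close the ring. The chloride in 22 therefore has the spatial arrangement opposite to C7 of 24 (R in 22, S in 24, with unchanged priority order). The reaction has to deliver C- and not O-alkylation, attack at the carbon between the hydroxyls, head-to-tail pairing and ring closure over oligomerisation. Nothing is left to do after it.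

**22 to 21 to 20, then 20 to 9 and 19.** The phenols of 22 are masked as triisopropylsilyl ethers in 21 until the last chemical step, and the saturated C3–C4 link of 21 comes from the alkene of 20. Compound 20 is cut at C3=C4 by cross-metathesis. This bond lies between the C1/C2 pair and the remote C7, so each fragment carries only stereocentres that can be made independently. Fragment 9 holds the arene, C1, C2 and the carbamate; fragment 19 holds C7 and all three chlorines. Because the carbamate and the chlorines are in place before the union, only saturation and desilylation follow it. The saturation has to be a metal-free hydrogen transfer that cannot cleave C–Cl bonds or the benzylic C–O bond.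

**9 to 7, then 7 to 2 and 3; 2 from 1.** The C1–C2 bond is cut by an asymmetric (Z)-crotylboration (through 4, 5 and 6). It sets C1 and C2 in one step and delivers C3 as a vinyl carbon, ready for metathesis. An aldol addition would set the same two centres but would leave C3 at the carboxyl oxidation level, costing protection, reduction, oxidation and methylenation; it is kept as a fallback. Aldehyde 2 is the bis-silyl ether of 1.

**19 to 18 to 17 to 16.** The dichloromethyl group comes from the aldehyde of 18, the aldehyde from the dioxolane of 17, and the C7 chloride of 17 from the alcohol 16 with inversion. The order is fixed: a free C7 hydroxyl and a C11 aldehyde would close to a six-membered lactol, so the alcohol is converted first, while C11 is still an acetal. These manipulations are done on a small fragment whose only other function is a terminal alkene.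

**16 to 13 and 14 (through 15); 13 to 10 and 11 (through 12).** The C8–C9 and C5–C6 bonds are cut. Enantioselective reduction of a C7 ketone was set aside, because the carbonyl would be flanked by two unbranched methylene chains that a chiral reductant cannot tell apart. C7 is instead taken from the stereocentre of (S)-epichlorohydrin 10. Both neighbours are attached by opening epoxides at their CH2 carbons, so C7 is never a reaction centre before the planned inversion.

## Alternatives that were turned down

**Alternative 1:** The disconnection is at the two C2–C3 bonds, with C1 taken back to a ketone and C4–C5 to an alkene. The forward key step is a twofold Claisen rearrangement run as a ring expansion. In an 18-membered ring each half would hold a (Z)-configured enol ether between the aryl-bearing C1 and the allylic C5. On heating, each enol carbon C2 bonds to the vinyl terminus C3 while the C5–O bond breaks, giving the 22-membered bis(aryl ketone) A1 with C2 set and (E)-alkenes at C4–C5.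
- For it: it is flask chemistry throughout; a chair transition state relays the C5 configuration to C2; the large ring is reached by expansion of a smaller ring closed by ester formation.
- Against it for this target: the enol ethers must come from ethylidenation of two hindered aryl ester carbonyls with Z control, and any geometric leak becomes a C2 epimer. C1 emerges as a ketone and needs a syn-selective reduction. After A1 there remain alkene saturation, ketone reduction, unmasking and oxidation of both side-chain ends, two deoxydichlorinations, carbamoylation and acidic removal of four MOM ethers next to benzylic carbamates, each performed twice on the macrocycle. The aryl–C7 stereocentre on a 2,6-dioxygenated ring still has to be made beforehand by other means.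
- Comparison: Alternative 1 is stronger in not depending on an enzyme accepting an unnatural substrate and in its rational control of C2. The chosen route offers a key step that forms the hardest bonds, the C7 centres and the ring together and ends at 24, in 12 steps overall.

**Alternative 2:** The disconnection is at the two C7–C8 bonds of a ring that is already closed. The forward key step is a double carbamate-directed benzylic lithiation at C7 and C7'. Each carbanion is captured at the boron of a four-carbon side-chain donor, and C8 then migrates from boron to C7 as the carbamate leaves. This gives the bis(tertiary boronic ester) A2, which still needs stereospecific protodeboronation.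
- For it: it is modular, since the side chain can be varied late; it rests on stereospecific flask precedent for benzylic substitution; it needs no enzyme.
- Against it for this target: the carbanion and the tertiary boronate sit on an arene with oxygen at both ortho positions, the most congested site of the molecule. Reversible boronate-complex formation and slow migration there would erode stereospecificity, and the MOM ethers invite competing ring lithiation. Both events must succeed on one macrocycle. The step does not make the ring, which needs a separate macrocyclisation. After A2 come protodeboronation, two acetal-to-dichloromethyl conversions, silyl ether to carbamate exchange and MOM removal.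
- Comparison: Alternative 2 is stronger in modularity. The chosen route offers ring closure and both C7 centres in one event, with no tertiary intermediate at the crowded carbon and no steps afterwards.

**Alternative 3:** The disconnection is at two ring bonds in each arene, so that arenes and macrocycle arise together. In the forward key step a cyclobutenone opens thermally to a vinylketene, which adds to the siloxyalkyne of a second molecule. Ring opening, six-electron closure and tautomerisation then build each benzene ring, and doing this twice head to tail closes the 22-membered ring to give A3.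
- For it: it is the most convergent option in bonds formed; the polarity of the ynol ether places C7 exactly between two oxygens; it avoids alkylating an electron-rich arene; C7 is set beforehand as a propargylic centre.
- Against it for this target: the monomer must carry a cyclobutenone and a silyl ynol ether as well as three stereocentres, which is long and delicate to make. Head-to-tail dimerisation has no template, and the dilution that favours ring closure slows the first bimolecular step while the vinylketene decays. After A3 the free phenols must be told apart from the C1 hydroxyl during carbamoylation, and both acetals must be converted to dichloromethyl groups before the final desilylations.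
- Comparison: Alternative 3 is equal or stronger in convergence and in the regiochemical placement of C7. The chosen route offers templated pairing in an active site, a monomer 22 reachable in 11 steps and the target directly from the key step.

Key step: step 12

## Route

Step 1
Reactants: 1 3,5-dihydroxybenzaldehyde
Product: 2 3,5-bis(triisopropylsilyloxy)benzaldehyde
Conditions: TIPSCl, imidazole, DMF, rt
Reagents that add atoms: chlorotriisopropylsilane, CC(C)[Si](Cl)(C(C)C)C(C)C
Why: Silylation of phenols with a silyl chloride and imidazole; the bulky aryl silyl ethers should resist the organometallic, mildly basic and neutral conditions ahead and still fall to buffered fluoride in step 11.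

Step 2
Reactants: 2 3,5-bis(triisopropylsilyloxy)benzaldehyde; 3 cis-but-2-ene
Product: 7 (1R,2S)-1-[3,5-bis(triisopropylsilyloxy)phenyl]-2-methylbut-3-en-1-ol, via (Z)-crotylpotassium 4 (not isolated), via (Z)-crotyldiisopinocampheylborane 5 (not isolated), via borinate ester 6 (not isolated)
Conditions: 3, KOtBu, n-BuLi, THF, −78 → −45 °C; (+)-Ipc2BOMe, −78 °C; BF3·OEt2; 2, −78 °C; then NaBO3·4H2O, THF/H2O, rt
Reagents that add atoms: none
Why: Brown asymmetric crotylboration through a closed six-membered chair transition state: the Z geometry of 5 gives the 1,2-syn relationship, and the isopinocampheyl groups of this antipode (the (−)-α-pinene series) direct the crotyl unit to the Re face of the aldehyde, setting C1 (R) and C2 (S) together. The vinyl group supplies C3 and the carbon lost in step 9.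

Step 3
Reactants: 7 (1R,2S)-1-[3,5-bis(triisopropylsilyloxy)phenyl]-2-methylbut-3-en-1-ol
Product: 9 (1R,2S)-1-[3,5-bis(triisopropylsilyloxy)phenyl]-2-methylbut-3-en-1-yl carbamate, via N-trichloroacetyl carbamate 8 (not isolated)
Conditions: Cl3CC(O)NCO, CH2Cl2, 0 °C; then neutral Al2O3, rt
Reagents that add atoms: trichloroacetyl isocyanate, O=C=NC(=O)C(Cl)(Cl)Cl
Why: Carbamoylation of a secondary alcohol by addition to an acyl isocyanate, followed by hydrolytic loss of the trichloroacetyl group on alumina; the neutral conditions should keep the aryl silyl ethers, and C1 is not a reaction centre.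

Step 4
Reactants: 10 (S)-epichlorohydrin; 11 allylmagnesium chloride
Product: 13 (S)-2-(but-3-en-1-yl)oxirane, via (S)-1-chlorohex-5-en-2-ol 12 (not isolated)
Conditions: 11, CuI (2 mol%), THF, −40 → 0 °C; then aq NaOH, rt
Reagents that add atoms: none
Why: CuI-catalysed Grignard opening of the epoxide at its CH2 carbon (C6), then base-induced intramolecular Williamson closure of the chlorohydrin; the stereocentre of 10 (the future C7) is never a reaction centre, so its configuration should pass unchanged into 13.

Step 5
Reactants: 13 (S)-2-(but-3-en-1-yl)oxirane; 14 2-(2-bromoethyl)-1,3-dioxolane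
Product: 16 (R)-1-(1,3-dioxolan-2-yl)oct-7-en-4-ol, via Grignard reagent 15 (not isolated)
Conditions: 14, Mg, THF, 25 °C; then 13, CuI (10 mol%), THF, −30 → 0 °C
Reagents that add atoms: none
Why: Grignard formation followed by CuI-catalysed SN2 opening of the terminal epoxide at CH2 (C8), which forms the C8–C9 bond without touching C7; the dioxolane carries C11 as a masked aldehyde.

Step 6
Reactants: 16 (R)-1-(1,3-dioxolan-2-yl)oct-7-en-4-ol
Product: 17 2-[(4S)-4-chlorooct-7-en-1-yl]-1,3-dioxolane
Conditions: PPh3, CCl4, MeCN, 0 → 50 °C
Reagents that add atoms: tetrachloromethane, ClC(Cl)(Cl)Cl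
Why: Appel reaction: chloride displaces the alkoxyphosphonium group in an SN2 step with inversion at C7, giving the C–Cl arrangement that a second inversion in step 12 turns into C7 of the target. The neutral conditions should spare the acetal and the alkene.

Step 7
Reactants: 17 2-[(4S)-4-chlorooct-7-en-1-yl]-1,3-dioxolane
Product: 18 (5S)-5-chloronon-8-enal
Conditions: 2 M HCl, THF, 40 °C
Reagents that add atoms: water, O
Why: Acid-catalysed acetal hydrolysis; nothing else in 17 is acid-sensitive, and with C7 already a chloride the freed aldehyde cannot close to a lactol.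

Step 8
Reactants: 18 (5S)-5-chloronon-8-enal
Product: 19 (5S)-5,9,9-trichloronon-1-ene
Conditions: Ph3PO (15 mol%), (COCl)2, CHCl3, rt
Reagents that add atoms: oxalyl chloride, O=C(Cl)C(Cl)=O
Why: Deoxydichlorination of an aldehyde by a chlorophosphonium salt regenerated from Ph3PO and oxalyl chloride (Appel-type activation of the carbonyl oxygen, then two chloride deliveries); the alkene and the secondary chloride are inert and no free chlorine is present.

Step 9
Reactants: 9 (1R,2S)-1-[3,5-bis(triisopropylsilyloxy)phenyl]-2-methylbut-3-en-1-yl carbamate; 19 (5S)-5,9,9-trichloronon-1-ene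
Product: 20 (1R,2S,3E,7S)-1-[3,5-bis(triisopropylsilyloxy)phenyl]-7,11,11-trichloro-2-methylundec-3-en-1-yl carbamate
Conditions: 19 (3 equiv), second-generation Hoveyda–Grubbs catalyst RuCl2(H2IMes)(=CH-C6H4-2-OiPr) (5 mol%), CH2Cl2, 40 °C
Reagents that add atoms: none
Why: Olefin cross-metathesis between the allylically branched, slowly homodimerising alkene 9 and an excess of the unhindered alkene 19 forms C3=C4; ruthenium carbenes tolerate carbamates, alkyl chlorides and silyl ethers, and the E/Z ratio does not matter because the alkene is reduced next.

Step 10
Reactants: 20 (1R,2S,3E,7S)-1-[3,5-bis(triisopropylsilyloxy)phenyl]-7,11,11-trichloro-2-methylundec-3-en-1-yl carbamate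
Product: 21 (1R,2S,7R)-1-[3,5-bis(triisopropylsilyloxy)phenyl]-7,11,11-trichloro-2-methylundecyl carbamate
Conditions: TsNHNH2, NaOAc, DME/H2O, 85 °C
Reagents that add atoms: none
Why: Diimide reduction: concerted syn transfer of two hydrogens from HN=NH generated in the flask; unlike hydrogenation over a metal surface it cannot cleave C–Cl bonds or the benzylic C–O bond, and no stereocentre is touched (the C7 descriptor changes only because the priorities change).

Step 11
Reactants: 21 (1R,2S,7R)-1-[3,5-bis(triisopropylsilyloxy)phenyl]-7,11,11-trichloro-2-methylundecyl carbamate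
Product: 22 (1R,2S,7R)-7,11,11-trichloro-1-(3,5-dihydroxyphenyl)-2-methylundecyl carbamate
Conditions: TBAF, AcOH, THF, 0 °C
Reagents that add atoms: none
Why: Fluoride-induced cleavage of aryl silyl ethers, which is fast because phenoxide leaves silicon readily; acetic acid buffering keeps the medium from becoming basic enough to eliminate HCl or attack the carbamate.

Step 12
Reactants: 22 (1R,2S,7R)-7,11,11-trichloro-1-(3,5-dihydroxyphenyl)-2-methylundecyl carbamate (two molecules)
Product: 24 the target, (1R,2S,7S,1'R,2'S,7'S)-[7.7]paracyclophane bis-carbamate, via linear head-to-tail dimer 23 (not isolated)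
Conditions: CylK (about 5 mol%), HEPES buffer pH 8, NaCl, MgCl2, CaCl2, 5% DMSO, 37 °C
Reagents that add atoms: none
Why: This is an enzyme-catalysed Friedel–Crafts alkylation: in the active site the resorcinol of one molecule of 22, activated by hydrogen bonding to basic residues, attacks C7 of a second molecule through the ring carbon between its hydroxyls, anti to the C–Cl bond, while the protein stabilises the departing chloride and loss of the ring proton restores the arene. The closest known reaction is the CylK-mediated dimerisation of 5-alkylresorcinols carrying a secondary chloride seven carbons from the ring, together with the same enzyme's intermolecular alkylation of resorcinols by secondary alkyl halides. The first alkylation is intermolecular and gives the linear dimer 23; the second is an intramolecular exo substitution at the remaining C7 chloride and closes the one new ring, the 22-membered paracyclophane. Both new stereocentres (C7 and C7') are controlled by the configuration of the C–Cl carbon fixed in steps 4–6, because each substitution is stereospecific with inversion. The step needs C- over O-alkylation, attack by the carbon flanked by both hydroxyls and not by its neighbours, and head-to-tail pairing over oligomerisation. The 5-alkylresorcinol pattern makes that carbon the doubly activated site, the seven-carbon spacing between ring and chloride matches the natural substrate, and the active site supplies the rest. The C1 carbamate and the dichloromethyl terminus are the only departures from the native substrate and lie away from the reacting atoms.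

## Compound list

1 | 3,5-dihydroxybenzaldehyde | O=Cc1cc(O)cc(O)c1 | starting material
2 | 3,5-bis(triisopropylsilyloxy)benzaldehyde | O=Cc1cc(O[Si](C(C)C)(C(C)C)C(C)C)cc(O[Si](C(C)C)(C(C)C)C(C)C)c1 | intermediate
3 | cis-but-2-ene | C/C=C\C | starting material
4 | (Z)-crotylpotassium | [K+].C/C=C\[CH2-] | intermediate (not isolated)
5 | (Z)-crotyldiisopinocampheylborane, isopinocampheyl groups of the (−)-α-pinene series | C/C=C\CB([C@H]1C[C@H]2C[C@@H]([C@@H]1C)C2(C)C)[C@H]1C[C@H]2C[C@@H]([C@@H]1C)C2(C)C | intermediate (not isolated)
6 | diisopinocampheylborinate ester of 7 | O([C@@H](c1cc(O[Si](C(C)C)(C(C)C)C(C)C)cc(O[Si](C(C)C)(C(C)C)C(C)C)c1)[C@@H](C)C=C)B([C@H]1C[C@H]2C[C@@H]([C@@H]1C)C2(C)C)[C@H]1C[C@H]2C[C@@H]([C@@H]1C)C2(C)C | intermediate (not isolated)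
7 | (1R,2S)-1-[3,5-bis(triisopropylsilyloxy)phenyl]-2-methylbut-3-en-1-ol | O[C@@H](c1cc(O[Si](C(C)C)(C(C)C)C(C)C)cc(O[Si](C(C)C)(C(C)C)C(C)C)c1)[C@@H](C)C=C | intermediate
8 | (1R,2S)-1-[3,5-bis(triisopropylsilyloxy)phenyl]-2-methylbut-3-en-1-yl N-(trichloroacetyl)carbamate | ClC(Cl)(Cl)C(=O)NC(=O)O[C@@H](c1cc(O[Si](C(C)C)(C(C)C)C(C)C)cc(O[Si](C(C)C)(C(C)C)C(C)C)c1)[C@@H](C)C=C | intermediate (not isolated)
9 | (1R,2S)-1-[3,5-bis(triisopropylsilyloxy)phenyl]-2-methylbut-3-en-1-yl carbamate | NC(=O)O[C@@H](c1cc(O[Si](C(C)C)(C(C)C)C(C)C)cc(O[Si](C(C)C)(C(C)C)C(C)C)c1)[C@@H](C)C=C | intermediate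
10 | (S)-epichlorohydrin, (S)-2-(chloromethyl)oxirane | ClC[C@@H]1CO1 | starting material
11 | allylmagnesium chloride | C=CC[Mg]Cl | starting material
12 | (S)-1-chlorohex-5-en-2-ol (present as its magnesium alkoxide) | C=CCC[C@H](O)CCl | intermediate (not isolated)
13 | (S)-2-(but-3-en-1-yl)oxirane | C=CCC[C@H]1CO1 | intermediate
14 | 2-(2-bromoethyl)-1,3-dioxolane | BrCCC1OCCO1 | starting material
15 | [2-(1,3-dioxolan-2-yl)ethyl]magnesium bromide | Br[Mg]CCC1OCCO1 | intermediate (not isolated)
16 | (R)-1-(1,3-dioxolan-2-yl)oct-7-en-4-ol | C=CCC[C@H](O)CCCC1OCCO1 | intermediate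
17 | 2-[(4S)-4-chlorooct-7-en-1-yl]-1,3-dioxolane | C=CCC[C@@H](Cl)CCCC1OCCO1 | intermediate
18 | (5S)-5-chloronon-8-enal | C=CCC[C@@H](Cl)CCCC=O | intermediate
19 | (5S)-5,9,9-trichloronon-1-ene | C=CCC[C@@H](Cl)CCCC(Cl)Cl | intermediate
20 | (1R,2S,3E,7S)-1-[3,5-bis(triisopropylsilyloxy)phenyl]-7,11,11-trichloro-2-methylundec-3-en-1-yl carbamate | NC(=O)O[C@@H](c1cc(O[Si](C(C)C)(C(C)C)C(C)C)cc(O[Si](C(C)C)(C(C)C)C(C)C)c1)[C@@H](C)/C=C/CC[C@@H](Cl)CCCC(Cl)Cl | intermediate
21 | (1R,2S,7R)-1-[3,5-bis(triisopropylsilyloxy)phenyl]-7,11,11-trichloro-2-methylundecyl carbamate | NC(=O)O[C@@H](c1cc(O[Si](C(C)C)(C(C)C)C(C)C)cc(O[Si](C(C)C)(C(C)C)C(C)C)c1)[C@@H](C)CCCC[C@@H](Cl)CCCC(Cl)Cl | intermediate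
22 | (1R,2S,7R)-7,11,11-trichloro-1-(3,5-dihydroxyphenyl)-2-methylundecyl carbamate (monomer) | NC(=O)O[C@@H](c1cc(O)cc(O)c1)[C@@H](C)CCCC[C@@H](Cl)CCCC(Cl)Cl | intermediate
23 | linear head-to-tail dimer: one aryl–C7 bond formed, one C7 chloride and one unsubstituted resorcinol remaining | NC(=O)O[C@@H](c1cc(O)cc(O)c1)[C@@H](C)CCCC[C@@H](CCCC(Cl)Cl)c1c(O)cc(cc1O)[C@H](OC(N)=O)[C@@H](C)CCCC[C@@H](Cl)CCCC(Cl)Cl | intermediate (not isolated)
24 | (1R,2S,7S,1'R,2'S,7'S)-7,7'-bis(4,4-dichlorobutyl)-2,2'-dimethyl[7.7]paracyclophane-1,1'-diyl dicarbamate with hydroxyls on both ring carbons next to each C7-bearing ring carbon | C[C@H]1CCCC[C@@H](CCCC(Cl)Cl)c2c(O)cc(cc2O)[C@H](OC(N)=O)[C@@H](C)CCCC[C@@H](CCCC(Cl)Cl)c2c(O)cc(cc2O)[C@@H]1OC(N)=O | target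

## Step count and least certain steps

Total: 12 steps. Longest linear sequence: 9 steps (steps 4–8, then 9–12); the arene branch (steps 1–3) joins at step 9.

**Step 12 (key step).** The most likely failure is unproductive binding. The C1 carbamate adds a polar, hydrogen-bonding group next to the nucleophilic ring and the dichloromethyl end changes the tail of the electrophile, so turnover may be slow. Alternatively the first alkylation may proceed while the ring closure of 23 stalls and linear material accumulates. The fallback takes the carbamate out of the enzymatic step and sets out from 7 and 19. Cross-metathesis as in step 9 should give the alkenol (1R,2S,3E,7S)-1-[3,5-bis(triisopropylsilyloxy)phenyl]-7,11,11-trichloro-2-methylundec-3-en-1-ol F1. Diimide reduction should give the saturated alcohol F2, and buffered fluoride the triol monomer 5-[(1R,2S,7R)-7,11,11-trichloro-1-hydroxy-2-methylundecyl]benzene-1,3-diol F3, which is closer to the native substrate. CylK should convert F3 into the cyclophane diol F4. Excess trichloroacetyl isocyanate would acylate all six hydroxyls of F4, giving the hexakis(N-trichloroacetylcarbamate) F5, which is not isolated. K2CO3 in methanol should then remove the trichloroacetyl groups and, through the fast base-induced loss of isocyanic acid from aryl carbamates, free the four phenols while the two alkyl carbamates stay. The fallback returns to the route at 24.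

**Step 2.** Incomplete enantiofacial control, or partial isomerisation of the (Z)-crotyl metal before borylation, would give the enantiomer or the anti isomer. The minor enantiomer becomes a hard-to-separate remote diastereomer after step 9. The fallback sets out from 2 and uses auxiliary control with separable diastereomers. Evans syn-aldol addition of commercial (R)-4-benzyl-3-propionyloxazolidin-2-one to 2 (Bu2BOTf, iPr2NEt, CH2Cl2, −78 → 0 °C) should give the (2R,3R)-aldol adduct F6. Silylation (TESOTf, 2,6-lutidine) gives the triethylsilyl ether F7, and LiBH4 removes the auxiliary to give the primary alcohol F8. Dess–Martin oxidation gives the aldehyde F9, and Wittig methylenation (Ph3PCH3Br, KN(SiMe3)2, THF) the silyl-protected alkene F10. PPTS in methanol then removes the triethylsilyl group without touching the aryl silyl ethers, returning to the route at 7.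

**Step 6.** Elimination of the activated secondary alcohol, or partial loss of stereochemical integrity through ion-pair return, would lower yield or enantiopurity at C7. The fallback sets out from 16 and separates activation from displacement. MsCl and Et3N give the mesylate (R)-1-(1,3-dioxolan-2-yl)oct-7-en-4-yl methanesulfonate F11, and LiCl in DMF at 50 °C displaces it in a clean SN2 step with inversion, returning at 17.

**Step 8.** Enolisation of the activated aldehyde can lead to a vinyl chloride in place of the geminal dichloride, or conversion may be incomplete. The fallback sets out from 18 and avoids oxygen activation. Condensation with N2H4·H2O in ethanol gives the hydrazone F12, and oxidation with CuCl2 and Et3N in methanol should deliver both chlorines with loss of nitrogen, returning at 19.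

## Further compounds

F1 | step 12 | (1R,2S,3E,7S)-1-[3,5-bis(triisopropylsilyloxy)phenyl]-7,11,11-trichloro-2-methylundec-3-en-1-ol | O[C@@H](c1cc(O[Si](C(C)C)(C(C)C)C(C)C)cc(O[Si](C(C)C)(C(C)C)C(C)C)c1)[C@@H](C)/C=C/CC[C@@H](Cl)CCCC(Cl)Cl
F2 | step 12 | (1R,2S,7R)-1-[3,5-bis(triisopropylsilyloxy)phenyl]-7,11,11-trichloro-2-methylundecan-1-ol | O[C@@H](c1cc(O[Si](C(C)C)(C(C)C)C(C)C)cc(O[Si](C(C)C)(C(C)C)C(C)C)c1)[C@@H](C)CCCC[C@@H](Cl)CCCC(Cl)Cl
F3 | step 12 | 5-[(1R,2S,7R)-7,11,11-trichloro-1-hydroxy-2-methylundecyl]benzene-1,3-diol | O[C@@H](c1cc(O)cc(O)c1)[C@@H](C)CCCC[C@@H](Cl)CCCC(Cl)Cl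
F4 | step 12 | cyclophane diol, the analogue of 24 with hydroxyls at C1 and C1' | C[C@H]1CCCC[C@@H](CCCC(Cl)Cl)c2c(O)cc(cc2O)[C@H](O)[C@@H](C)CCCC[C@@H](CCCC(Cl)Cl)c2c(O)cc(cc2O)[C@@H]1O
F5 | step 12 | hexakis(N-trichloroacetylcarbamate) of F4 | C[C@H]1CCCC[C@@H](CCCC(Cl)Cl)c2c(OC(=O)NC(=O)C(Cl)(Cl)Cl)cc(cc2OC(=O)NC(=O)C(Cl)(Cl)Cl)[C@H](OC(=O)NC(=O)C(Cl)(Cl)Cl)[C@@H](C)CCCC[C@@H](CCCC(Cl)Cl)c2c(OC(=O)NC(=O)C(Cl)(Cl)Cl)cc(cc2OC(=O)NC(=O)C(Cl)(Cl)Cl)[C@@H]1OC(=O)NC(=O)C(Cl)(Cl)Cl
F6 | step 2 | (R)-4-benzyl-3-[(2R,3R)-3-[3,5-bis(triisopropylsilyloxy)phenyl]-3-hydroxy-2-methylpropanoyl]oxazolidin-2-one | O[C@@H](c1cc(O[Si](C(C)C)(C(C)C)C(C)C)cc(O[Si](C(C)C)(C(C)C)C(C)C)c1)[C@@H](C)C(=O)N1C(=O)OC[C@H]1Cc1ccccc1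
F7 | step 2 | (R)-4-benzyl-3-[(2R,3R)-3-[3,5-bis(triisopropylsilyloxy)phenyl]-2-methyl-3-(triethylsilyloxy)propanoyl]oxazolidin-2-one | CC[Si](CC)(CC)O[C@@H](c1cc(O[Si](C(C)C)(C(C)C)C(C)C)cc(O[Si](C(C)C)(C(C)C)C(C)C)c1)[C@@H](C)C(=O)N1C(=O)OC[C@H]1Cc1ccccc1
F8 | step 2 | (2S,3R)-3-[3,5-bis(triisopropylsilyloxy)phenyl]-2-methyl-3-(triethylsilyloxy)propan-1-ol | CC[Si](CC)(CC)O[C@@H](c1cc(O[Si](C(C)C)(C(C)C)C(C)C)cc(O[Si](C(C)C)(C(C)C)C(C)C)c1)[C@@H](C)CO
F9 | step 2 | (2R,3R)-3-[3,5-bis(triisopropylsilyloxy)phenyl]-2-methyl-3-(triethylsilyloxy)propanal | CC[Si](CC)(CC)O[C@@H](c1cc(O[Si](C(C)C)(C(C)C)C(C)C)cc(O[Si](C(C)C)(C(C)C)C(C)C)c1)[C@@H](C)C=O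
F10 | step 2 | triethylsilyl ether of 7, (1R,2S)-configured | CC[Si](CC)(CC)O[C@@H](c1cc(O[Si](C(C)C)(C(C)C)C(C)C)cc(O[Si](C(C)C)(C(C)C)C(C)C)c1)[C@@H](C)C=C
F11 | step 6 | (R)-1-(1,3-dioxolan-2-yl)oct-7-en-4-yl methanesulfonate | C=CCC[C@H](OS(C)(=O)=O)CCCC1OCCO1
F12 | step 8 | (5S)-5-chloronon-8-enal hydrazone | C=CCC[C@@H](Cl)CCC/C=N/N
A1 | alternative 1 | 22-membered cyclophane bis(aryl ketone) with C2 set, (E)-alkenes at C4–C5, MOM-protected resorcinols and 4-(triisopropylsilyloxy)butyl side chains | C[C@H]1C/C=C/C[C@@H](CCCCO[Si](C(C)C)(C(C)C)C(C)C)c2c(OCOC)cc(cc2OCOC)C(=O)[C@@H](C)C/C=C/C[C@@H](CCCCO[Si](C(C)C)(C(C)C)C(C)C)c2c(OCOC)cc(cc2OCOC)C1=O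
A2 | alternative 2 | cyclophane bis(tertiary C7 pinacol boronic ester) with 4,4-dimethoxybutyl side chains, MOM-protected resorcinols and C1 tert-butyldimethylsilyl ethers | C[C@H]1CCCC[C@@](B3OC(C)(C)C(C)(C)O3)(CCCC(OC)OC)c2c(OCOC)cc(cc2OCOC)[C@H](O[Si](C)(C)C(C)(C)C)[C@@H](C)CCCC[C@@](B3OC(C)(C)C(C)(C)O3)(CCCC(OC)OC)c2c(OCOC)cc(cc2OCOC)[C@@H]1O[Si](C)(C)C(C)(C)C
A3 | alternative 3 | cyclophane with each resorcinol as its mono-triisopropylsilyl ether, C1 tert-butyldimethylsilyl ethers and 4,4-dimethoxybutyl side chains | C[C@H]1CCCC[C@@H](CCCC(OC)OC)c2c(O)cc(cc2O[Si](C(C)C)(C(C)C)C(C)C)[C@H](O[Si](C)(C)C(C)(C)C)[C@@H](C)CCCC[C@@H](CCCC(OC)OC)c2c(O)cc(cc2O[Si](C(C)C)(C(C)C)C(C)C)[C@@H]1O[Si](C)(C)C(C)(C)C
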